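**Retrosynthetic overview**
1. Target 14 ⇒ 13: the last C–O bond (C7–OH) comes from allylic hydroxylation of the 8(17)-alkene.
2. 13 ⇒ 8: C2–O by enolate hydroxylation, 3α-OH by bulky hydride, then the angelate ester from diol 11 and angelic anhydride 12.
3. 8 ⇒ 5 ⇒ 4: exocyclic alkene by dehydration of the C8 tertiary alcohol; C20 acetate from the C20 alcohol.
4. Key disconnection: the C20–O bond of 4 ⇒ C20–H of 3-oxosclareol 3 (new enzymatic hydroxylation of the angular methyl); 3 ⇒ (−)-sclareol 1 by enzymatic C3–H hydroxylation and oxidation.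
5. No ring is formed: rings A and B and stereocentres C5, C9, C10, C13 come intact from sclareol; C2, C3 and C7 are set in C–O/C–H bond-forming steps.

Assumption: labdane numbering (C17 = exocyclic CH2, C20 = the CH2OAc carbon on C10; α = face opposite C20); the SMILES is read as (2R,3S,5R,7R,9R,10R,13R), i.e. a normal labdane with the ring fusion and C13 of (−)-sclareol, 2α-angelate, 3α-OH, 7α-OH.

**Step 1**
Reactants: 1 (−)-sclareol [(13R)-labd-14-ene-8α,13-diol]
Product: 2 3β-hydroxysclareol [(13R)-labd-14-ene-3β,8α,13-triol]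
Conditions: C3-selective engineered cytochrome P450 BM3 variant (E. coli lysate), NADP+ (cat.), glucose dehydrogenase, D-glucose, air, phosphate buffer pH 8, 25 °C
Reagents that add atoms: dioxygen, O=O
Why: Known biocatalytic C(sp3)–H hydroxylation (hydrogen abstraction/oxygen rebound) of sclareol at the equatorial 3β-position by engineered BM3 variants; the new C3 centre is erased in step 2, so only site selectivity matters.

**Step 2**
Reactants: 2 3β-hydroxysclareol
Product: 3 3-oxosclareol [(13R)-8α,13-dihydroxylabd-14-en-3-one]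
Conditions: Dess–Martin periodinane, pyridine, CH2Cl2, 0 °C to rt
Reagents that add atoms: none
Why: Dess–Martin oxidation of the only secondary alcohol; the two tertiary alcohols cannot be oxidised and the buffered medium spares the tertiary allylic alcohol.

**Step 3**
Reactants: 3 3-oxosclareol
Product: 4 20-hydroxy-3-oxosclareol [(13R)-8α,13,20-trihydroxylabd-14-en-3-one]
Conditions: proposed C20-selective P450 BM3 variant (evolved from the step 1 enzyme; E. coli lysate), NADP+ (cat.), glucose dehydrogenase, D-glucose, air, phosphate buffer pH 8, 25 °C, stopped at about 70% conversion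
Reagents that add atoms: dioxygen, O=O
Why: Proposed new method: an evolved P450 BM3 variant that hydroxylates the angular C20 methyl of a labdane, which has not been shown on this skeleton; the ferryl-oxo porphyrin radical cation (iron formally tetravalent) abstracts a hydrogen atom from C20 and the resulting neopentyl-type radical, which has no β-hydrogen and no fast rearrangement, recombines with the iron-bound hydroxyl (oxygen rebound); selectivity is to be built in by directed evolution (active-site saturation mutagenesis, LC–MS screening on 3) so that the 3-ketone, which also deactivates the ring A C–H bonds inductively, and the 8α/13-hydroxyls anchor the substrate with its β-face and C20 over the heme; the closest known reaction type is P450 hydroxylation of angular methyl groups (C19 of steroids by CYP19A1 and fungal 19-hydroxylases, C20 of abietanes by CYP76AK enzymes) together with the BM3-variant C3 hydroxylation of step 1; no stereocentre is created.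

**Step 4**
Reactants: 4 20-hydroxy-3-oxosclareol
Product: 5 20-acetoxy-3-oxosclareol [(13R)-20-acetoxy-8α,13-dihydroxylabd-14-en-3-one]
Conditions: Ac2O (1.2 equiv), pyridine, DMAP (cat.), CH2Cl2, 0 °C
Reagents that add atoms: acetic anhydride, CC(=O)OC(C)=O
Why: Nucleophile-catalysed acylation of the only primary alcohol; the tertiary 8- and 13-hydroxyls do not react at 0 °C.

**Step 5**
Reactants: 5 20-acetoxy-3-oxosclareol
Product: 8 (13R)-20-acetoxy-13-hydroxylabda-8(17),14-dien-3-one, via 13-O-TMS ether 6 (not isolated), via 13-O-TMS diene 7 (not isolated)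
Conditions: TMSCl (1.1 equiv), imidazole, CH2Cl2, 0 °C; then pyridine, SOCl2, −78 °C; aq. NaHCO3; then citric acid (cat.), MeOH, 0 °C
Reagents that add atoms: none
Why: Chlorosulfite E2 dehydration with Hofmann-type regioselectivity: the equatorial 8α leaving group has only the C17–H bonds anti-periplanar, so the exocyclic alkene forms, while the unhindered 13-OH is masked in the flask as its TMS ether (the hindered 8-OH is not silylated) and released on work-up; no stereocentre is created.

**Step 6**
Reactants: 8 (13R)-20-acetoxy-13-hydroxylabda-8(17),14-dien-3-one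
Product: 10 (13R)-20-acetoxy-2α,13-dihydroxylabda-8(17),14-dien-3-one, via disodium enolate 9 (not isolated)
Conditions: NaN(SiMe3)2 (2.2 equiv), THF, −78 °C; then (±)-trans-2-(phenylsulfonyl)-3-phenyloxaziridine, −78 °C; NH4Cl
Reagents that add atoms: 2-(phenylsulfonyl)-3-phenyloxaziridine, O=S(=O)(c1ccccc1)N1OC1c1ccccc1
Why: Davis enolate hydroxylation: only C2 can enolise (C4 is quaternary) and the oxaziridine attacks from the α-face, the β-face being shielded by the axial C19 methyl and C20 acetoxymethyl groups, giving the equatorial 2α-OH (also the thermodynamic epimer).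

**Step 7**
Reactants: 10 (13R)-20-acetoxy-2α,13-dihydroxylabda-8(17),14-dien-3-one
Product: 11 (13R)-20-acetoxylabda-8(17),14-diene-2α,3α,13-triol
Conditions: LiBH(s-Bu)3 (3.5 equiv), THF, −78 °C; aq. NH4Cl
Reagents that add atoms: none
Why: Bulky-hydride ketone reduction: equatorial delivery from the β-side, as for other 4,4-dimethyl-3-ketones, gives the axial 3α-alcohol (cis-2α,3α-diol); the hindered neopentyl acetate and both alkenes are inert at −78 °C.

**Step 8**
Reactants: 11 (13R)-20-acetoxylabda-8(17),14-diene-2α,3α,13-triol; 12 angelic anhydride [(Z)-2-methylbut-2-enoic anhydride]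
Product: 13 (13R)-20-acetoxy-2α-angeloyloxylabda-8(17),14-diene-3α,13-diol
Conditions: Cs2CO3, MeCN, rt
Reagents that add atoms: none
Why: Base-mediated acylation with the anhydride and no nucleophilic catalyst, which avoids Z-to-E isomerisation of the angelate; the equatorial 2α-OH reacts far faster than the axial neopentyl 3α-OH or the tertiary 13-OH.

**Step 9**
Reactants: 13 (13R)-20-acetoxy-2α-angeloyloxylabda-8(17),14-diene-3α,13-diol
Product: 14 target, (13R)-20-acetoxy-2α-angeloyloxylabda-8(17),14-diene-3α,7α,13-triol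
Conditions: SeO2 (0.3 equiv), t-BuOOH (2 equiv), CH2Cl2, 0 °C to rt
Reagents that add atoms: tert-butyl hydroperoxide, CC(C)(C)OO; selenium dioxide, O=[Se]=O (catalytic oxygen carrier)
Why: Riley/Sharpless allylic oxidation: ene reaction at C17 with loss of a C7 hydrogen (CH2 preferred over the C9 methine), then a [2,3]-sigmatropic shift that returns the exocyclic alkene and delivers oxygen axially to C7, giving 7α-OH as known for labd-8(17)-enes; the vinyl group has no allylic hydrogen and the electron-poor angelate is unreactive.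

**Compound list**
1 | (−)-sclareol, (13R)-labd-14-ene-8α,13-diol | C=C[C@](C)(O)CC[C@H]1[C@](C)(O)CC[C@H]2C(C)(C)CCC[C@]12C | starting material
2 | 3β-hydroxysclareol | C=C[C@](C)(O)CC[C@H]1[C@](C)(O)CC[C@H]2C(C)(C)[C@@H](O)CC[C@]12C | intermediate
3 | 3-oxosclareol | C=C[C@](C)(O)CC[C@H]1[C@](C)(O)CC[C@H]2C(C)(C)C(=O)CC[C@]12C | intermediate
4 | 20-hydroxy-3-oxosclareol | C=C[C@](C)(O)CC[C@H]1[C@](C)(O)CC[C@H]2C(C)(C)C(=O)CC[C@]12CO | intermediate
5 | 20-acetoxy-3-oxosclareol | C=C[C@](C)(O)CC[C@H]1[C@](C)(O)CC[C@H]2C(C)(C)C(=O)CC[C@]12COC(C)=O | intermediate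
6 | 13-O-trimethylsilyl ether of 5 (not isolated) | C=C[C@](C)(O[Si](C)(C)C)CC[C@H]1[C@](C)(O)CC[C@H]2C(C)(C)C(=O)CC[C@]12COC(C)=O | intermediate
7 | 13-O-trimethylsilyl ether of 8 (not isolated) | C=C[C@](C)(O[Si](C)(C)C)CC[C@H]1C(=C)CC[C@H]2C(C)(C)C(=O)CC[C@]12COC(C)=O | intermediate
8 | (13R)-20-acetoxy-13-hydroxylabda-8(17),14-dien-3-one | C=C[C@](C)(O)CC[C@H]1C(=C)CC[C@H]2C(C)(C)C(=O)CC[C@]12COC(C)=O | intermediate
9 | disodium 13-alkoxide/C2–C3 enolate of 8 (not isolated) | C=C[C@](C)([O-])CC[C@H]1C(=C)CC[C@H]2C(C)(C)C([O-])=CC[C@]12COC(C)=O.[Na+].[Na+] | intermediate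
10 | (13R)-20-acetoxy-2α,13-dihydroxylabda-8(17),14-dien-3-one | C=C[C@](C)(O)CC[C@H]1C(=C)CC[C@H]2C(C)(C)C(=O)[C@H](O)C[C@]12COC(C)=O | intermediate
11 | (13R)-20-acetoxylabda-8(17),14-diene-2α,3α,13-triol | C=C[C@](C)(O)CC[C@H]1C(=C)CC[C@H]2C(C)(C)[C@H](O)[C@H](O)C[C@]12COC(C)=O | intermediate
12 | angelic anhydride | C/C=C(/C)C(=O)OC(=O)/C(C)=C\C | starting material
13 | (13R)-20-acetoxy-2α-angeloyloxylabda-8(17),14-diene-3α,13-diol | C=C[C@](C)(O)CC[C@H]1C(=C)CC[C@H]2C(C)(C)[C@H](O)[C@H](OC(=O)/C(C)=C\C)C[C@]12COC(C)=O | intermediate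
14 | (13R)-20-acetoxy-2α-angeloyloxylabda-8(17),14-diene-3α,7α,13-triol | C=C[C@](C)(O)CC[C@H]1C(=C)[C@H](O)C[C@H]2C(C)(C)[C@H](O)[C@H](OC(=O)/C(C)=C\C)C[C@]12COC(C)=O | target

**Total step count:** 9. **Longest linear sequence:** 9 steps (1 to 14).

**Steps most likely to fail**

Step 3 (the new C20 hydroxylation). The variant does not yet exist. It may hydroxylate C2, C6/C7, C12 or the C4 methyls instead, epoxidise the vinyl group, or over-oxidise C20 to the aldehyde. Fallback with known chemistry, setting out from 3 and coming back at 8: the halohydrin / hypoiodite / zinc relay that is the classical route to 19-hydroxy steroids, applied to the 8(17)-alkene.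
- 3 is silylated at the unhindered 13-OH (Et3SiOTf, 2,6-lutidine, −78 °C) to the 13-O-triethylsilyl ether of 3-oxosclareol F1.
- F1 is dehydrated as in step 5 (SOCl2, pyridine, −78 °C) to the 13-O-triethylsilyl diene ketone F2.
- NBS in aqueous THF (NaHCO3, 0 °C) puts bromine on C17 and water on C8 anti to the α-bromonium, giving the 17-bromo-8β-hydroxy compound F3. Any 8α-hydroxy epimer returns F2 with zinc and is recycled.
- PhI(OAc)2, I2, cyclohexane, visible light: the 8β-alkoxy radical abstracts hydrogen from the 1,3-diaxial C20 methyl (1,5-hydrogen transfer) and closes the 17-bromo-8β,20-epoxide F4.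
- Zn dust, NH4Cl, EtOH, 60 °C: reductive elimination of the β-bromo ether restores the exocyclic alkene and frees the C20 alcohol, giving the 13-O-triethylsilyl 20-hydroxy diene ketone F5.
- Ac2O, pyridine gives the 20-acetate F6, and HF·pyridine in THF removes the silyl group to give 8.

Step 5 (dehydration). The elimination may give the endocyclic C7–C8 (and C8–C9) alkenes instead of the exocyclic one, and the selective silylation of 13-OH over 8-OH may be incomplete. Fallback, setting out from 5 (through 6) and coming back at 7: regiochemistry is corrected after the elimination instead of during it. 6 is dehydrated without regard to regiochemistry (Burgess reagent, benzene, 50 °C), and the main endocyclic product, the 13-O-trimethylsilyl labda-7,14-dien-3-one F7, is converted into the less substituted exocyclic isomer 7 by catalytic contra-thermodynamic positional alkene isomerisation ((Bu4N)4[W10O32] and Co(dmgH)2(py)Cl, MeCN, near-UV light). The citric acid/MeOH work-up of step 5 then gives 8.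

Step 7 (3α-selective reduction). The free 2α-alkoxide may erode the facial selectivity and give the 2α,3β-diol. Fallback, setting out from 10 and coming back at 13: the order of esterification and reduction is reversed and the reduction is put under catalyst control. 10 is esterified with 12 (Cs2CO3, MeCN) to the 2α-angeloyloxy-3-ketone F8. The ketone is then reduced with catecholborane and the CBS oxazaborolidine enantiomer that delivers hydride to the β-face (by the usual model (S)-2-methyl-CBS, the quaternary C4 acting as the large group) in toluene at −78 °C, giving 13 directly.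

**Further compounds**
F1 | step 3 | (13R)-8α-hydroxy-13-(triethylsilyloxy)labd-14-en-3-one | C=C[C@](C)(O[Si](CC)(CC)CC)CC[C@H]1[C@](C)(O)CC[C@H]2C(C)(C)C(=O)CC[C@]12C
F2 | step 3 | (13R)-13-(triethylsilyloxy)labda-8(17),14-dien-3-one | C=C[C@](C)(O[Si](CC)(CC)CC)CC[C@H]1C(=C)CC[C@H]2C(C)(C)C(=O)CC[C@]12C
F3 | step 3 | (13R)-17-bromo-8β-hydroxy-13-(triethylsilyloxy)-8-epi-labd-14-en-3-one | C=C[C@](C)(O[Si](CC)(CC)CC)CC[C@H]1[C@@](CBr)(O)CC[C@H]2C(C)(C)C(=O)CC[C@]12C
F4 | step 3 | (13R)-17-bromo-8β,20-epoxy-13-(triethylsilyloxy)-8-epi-labd-14-en-3-one | C=C[C@](C)(O[Si](CC)(CC)CC)CC[C@H]1[C@@](CBr)(O3)CC[C@H]2C(C)(C)C(=O)CC[C@]12C3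
F5 | step 3 | (13R)-20-hydroxy-13-(triethylsilyloxy)labda-8(17),14-dien-3-one | C=C[C@](C)(O[Si](CC)(CC)CC)CC[C@H]1C(=C)CC[C@H]2C(C)(C)C(=O)CC[C@]12CO
F6 | step 3 | (13R)-20-acetoxy-13-(triethylsilyloxy)labda-8(17),14-dien-3-one | C=C[C@](C)(O[Si](CC)(CC)CC)CC[C@H]1C(=C)CC[C@H]2C(C)(C)C(=O)CC[C@]12COC(C)=O
F7 | step 5 | (13R)-20-acetoxy-13-(trimethylsilyloxy)labda-7,14-dien-3-one | C=C[C@](C)(O[Si](C)(C)C)CC[C@H]1C(C)=CC[C@H]2C(C)(C)C(=O)CC[C@]12COC(C)=O
F8 | step 7 | (13R)-20-acetoxy-2α-angeloyloxy-13-hydroxylabda-8(17),14-dien-3-one | C=C[C@](C)(O)CC[C@H]1C(=C)CC[C@H]2C(C)(C)C(=O)[C@H](OC(=O)/C(C)=C\C)C[C@]12COC(C)=O
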